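## Structural features

The target is a 2,3-dihydro-1-benzofuran in which benzene ring A is fused to the five-membered oxygen ring B (O1, C2, C3, C3a, C7a). C2 carries a 3-oxoprop-1-en-2-yl group (an α-substituted acrolein), C3 a 3-methylbutanoyloxy group, and C5, which is para to O1, a 1-acyloxyethyl chain esterified with (2R)-2-methylbutanoic acid. Of the four stereocentres, C2 (R) and C3 (S) are neighbours on ring B and trans to each other, whereas the side-chain carbinol carbon (R) and the α-carbon of its acid (R) are linked through the ester oxygen and lie too far from ring B to be controlled from it. Both esters sit on benzylic carbons that O1 activates (C3 through the ortho position, the side chain through the para position): acid can ionise either, loss of 3-methylbutanoic acid across C2–C3 would aromatise ring B to a benzofuran, and a phenoxide para to the side-chain ester would expel the carboxylate and form a para-quinone methide. The enal is a polymerisable Michael acceptor that can also slip into conjugation with C2, and the α-centre of the 2-methylbutanoate does not tolerate strong base. The real difficulty is therefore to set the trans C2/C3 pair beside a branched three-carbon arm, to place two different acyl groups on two secondary benzylic oxygens, and to do so without acid and without ever generating a phenoxide para to a benzylic ester. The key step uses the fact that C3a is the ortho carbon of a phenol whose para position is occupied (O1 sits on C7a) and that C3, C2 and the three carbons of the future propenyl arm correspond to the formyl carbon, the epoxide CH and the CMe2 unit of 3,3-dimethyloxirane-2-carbaldehyde, so that C3a–C3 and O1–C2 can be formed in one flask with the configuration of C2 relayed from the epoxide.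

## Logic of the disconnections

The first cut is the C=O bond at the formyl carbon of 17, which is returned through the C–O bond of 16 to the C–H bonds of the allylic methyl group of 15. The enal is the most reactive group of 17 and tolerates neither nucleophiles nor base, so it is introduced last. The gain is an unfunctionalised 2-propenyl group that can be carried through the esterifications. The forward oxidation has to choose the methyl group over the allylic C2–H and must not ionise either benzylic ester.

Next the acyl C–O bond of the side-chain ester of 15 is cut, giving 13 and 14. This removes one stereocentre and the para-benzylic ester from every earlier intermediate and lets the purchased acid enter late and convergently. The forward esterification must run under neutral conditions, because the carbinol of 13 ionises in acid and the α-centre of 14 epimerises in strong base.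

The O–H of 13 is masked by going back to the Si–O bond of 12. A silyl ether is chosen because a siloxide, unlike a carboxylate, is not expelled from the position para to a phenoxide, and the earlier steps must pass through such a phenoxide. The price is one protecting-group removal, which has to leave the C3 ester in place.

The C=C bond of the 2-propenyl group in 12 is traced to the C–O bond of the tertiary alcohol in 11 by formal addition of water. A tertiary carbinol on the carbon attached to C2 is exactly what an epoxide opening at C2 leaves behind, so this cut prepares the key step. The forward dehydration must remove a methyl hydrogen and not the C2–H, whose loss would lead to an enol ether and then to an aromatic benzofuran.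

The acyl C–O bond at C3 of 11 is cut to give 10. A secondary and a tertiary hydroxyl are easy to tell apart, so no protecting group is needed, and the ester also covers the C3 oxygen during the dehydration. The only demand on the forward step is that acylation stops at the secondary hydroxyl.

Ring B of 10 is opened by cutting C3a–C3 and O1–C2, which leads through 9 and 8 to 4 and 7. These are the two bonds that the ortho carbon and the oxygen of a phenol can make to the carbonyl carbon and the α-carbon of an epoxy aldehyde. The gain is the largest of the route: a bicyclic diol with two ring stereocentres becomes a para-substituted phenol and a five-carbon aldehyde with one stereocentre. The forward step must alkylate carbon and not oxygen, must add to the face of the aldehyde that gives the syn adduct, and must open the epoxide at its secondary carbon with inversion.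

4 is simplified by cutting the aryl O–acetyl bond (to 3), the O–Si bond (to 2) and the carbinol C–H bond (to 1). Starting from the aryl acetate means the phenol is never free while the benzylic carbinol is formed and silylated, and it can then be released by a nucleophile too mild to touch the silyl ether. The reduction of 1 must set the (R) centre by catalyst control, since nothing else in the molecule can direct it.

7 is taken back to 6 by reduction of the formyl group, and 6 to 5 by removal of the epoxide oxygen (two C–O bonds). An allylic alcohol is the substrate class for which enantioselective epoxidation is most dependable, and the single centre made there is the source of C2 and, by relay, of C3. The epoxidation must give high enantiomeric purity, because an enantiomeric impurity in 7 would appear in 10 as a diastereomer that differs only at centres remote from the side chain.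

## Other disconnections considered

Alternative 1: The cut is C2–C3 together with O1–C2. Ring B would be assembled from the salicylaldehyde (1R)-1-(3-formyl-4-hydroxyphenyl)ethyl (2R)-2-methylbutanoate A1 and the ylide of a chiral S-methallyl sulfonium salt such as (2R,5R)-2,5-dimethyl-1-(2-methylprop-2-en-1-yl)thiolan-1-ium bromide A2 (the sense of induction would have to be established).
- Forward key step: Cs2CO3 would generate the ylide, its carbanion carbon would add to the formyl group, and the phenoxide oxygen would displace the sulfide from the same carbon to give (1R)-1-[(2R,3S)-3-hydroxy-2-(prop-1-en-2-yl)-2,3-dihydro-1-benzofuran-5-yl]ethyl (2R)-2-methylbutanoate A3.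
- In its favour: the aryl–carbon bond would come from a dependable ortho-formylation, the 2-propenyl group arrives intact so no tertiary alcohol has to be dehydrated, and no volatile epoxy aldehyde is handled. Acylation and allylic oxidation would finish the synthesis, so on step economy it is the better plan by about two steps.
- Against it here: C2 and C3 are both new and both depend on the sulfonium reagent, which must control the absolute sense at the ylide carbon and, through the betaine geometry, the trans relationship. The betaine alkoxide can close to a vinyl epoxide in competition with the phenoxide, and allyl ylides can react through the γ-carbon or rearrange by a [2,3]-shift. A1 is also a phenol with a carboxylate para-benzylic to it, so carbonate threatens the same fragmentation to a quinone methide; the formyl group tempers the phenoxide, which counts for the alternative, but the silyl detour would probably still be needed.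
- Comparison: in structure the two plans treat the side chain equally. In mechanism the chosen plan puts only C3 at risk, because C2 is relayed by an SN2 inversion from an epoxidation-derived centre, whereas Alternative 1 puts both ring centres at risk in one step and needs a stoichiometric chiral reagent that has to be made.

Alternative 2: The cut is O1–C2 and the bond between the α-carbon of the enal and its carbonyl carbon. The precursor is the allenyl phenol (1R)-1-{3-[(1R)-1-{[tert-butyl(dimethyl)silyl]oxy}buta-2,3-dien-1-yl]-4-hydroxyphenyl}ethyl (2R)-2-methylbutanoate A4.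
- Forward key step: PdCl2 would activate the allene, the phenol oxygen would add to the allene carbon next to C3, the vinylpalladium at the central carbon would insert CO, and N,O-dimethylhydroxylamine would intercept the acyl palladium while CuCl2 returns zerovalent palladium to the divalent state. The product would be the Weinreb amide (1R)-1-[(2R,3S)-3-{[tert-butyl(dimethyl)silyl]oxy}-2-{3-[methoxy(methyl)amino]-3-oxoprop-1-en-2-yl}-2,3-dihydro-1-benzofuran-5-yl]ethyl (2R)-2-methylbutanoate A5.
- In its favour: the three-carbon arm is delivered at the carboxyl oxidation level with the 1,1-disubstituted alkene in place, so neither a dehydration nor a late allylic C–H oxidation is needed; on the logic of the enal this alternative is the better one. The medium is not basic, so the phenol of A4 is never a phenoxide; on this point too it is better.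
- Against it here: C2 is created in the oxypalladation and can only be controlled by the neighbouring silyloxy-bearing C3, a 1,2-induction for which a trans preference is not assured. The oxygen may add to the distal allene terminus instead, and HCl released in the copper cycle meets a silyl ether and an ionisable benzylic ester. A5 must still be reduced to the aldehyde in the presence of an ester without conjugate reduction, and the C3 silyl ether must be exchanged for the 3-methylbutanoate. A4 itself needs an enantioselective allenyl transfer to a salicylaldehyde with control of allenyl versus propargyl regiochemistry.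
- Comparison: control of C3 is equal in principle (reagent control there, relay here), control of C2 is weaker (substrate-directed addition against a stereospecific SN2 reaction), and the step count is at best equal once the amide reduction and the protecting-group exchange are counted.

Alternative 3: The cut is O1–C2 of the target, made by a 1,2-shift of the aryl oxygen, with the carbon skeleton taken from the chromene (1R)-1-(2,2-dimethyl-2H-chromen-6-yl)ethyl (2R)-2-methylbutanoate A6. Catalyst-controlled epoxidation of A6 and opening at the benzylic carbon by 3-methylbutanoic acid would give the trans chromanol (1R)-1-[(3R,4S)-3-hydroxy-2,2-dimethyl-4-[(3-methylbutanoyl)oxy]-3,4-dihydro-2H-chromen-6-yl]ethyl (2R)-2-methylbutanoate A7.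
- Forward key step: Tf2O and 2,6-di-tert-butylpyridine would convert the C3 hydroxyl of A7 into a triflate, the ring oxygen would displace it from the rear with inversion, the six-membered ring would contract, and the tertiary cation left at the CMe2 carbon would lose a methyl proton. The product, (1R)-1-[(2R,3S)-3-[(3-methylbutanoyl)oxy]-2-(prop-1-en-2-yl)-2,3-dihydro-1-benzofuran-5-yl]ethyl (2R)-2-methylbutanoate A8, is the same compound as 15.
- In its favour: 2,2-dimethylchromenes are among the best substrates for enantioselective epoxidation with (salen)MnCl catalysts, so the absolute configuration would rest on catalyst control at least equal to that of the allylic alcohol epoxidation used here. The trans relationship follows from two stereospecific displacements. The 2-propenyl group and both esters are in place when ring B forms, so no separate dehydration or protecting-group exchange is needed, and the step count is lower by two or three, which is better.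
- Against it here: the opening of the chromene epoxide occurs at a carbon that is benzylic and ortho to the ring oxygen, so partial SN1 character and erosion of the trans relationship must be expected. The triflate of A7 has outlets other than the aryloxy shift (participation by the neighbouring ester carbonyl, methyl migration from the CMe2 carbon, elimination), and the shift needs the C–OTf bond antiperiplanar to the C2–O1 bond. The tertiary cation may be captured instead of losing a proton, triflic acid, even buffered, is what the two benzylic esters tolerate least, and A6 has to be built on a phenol with a para-benzylic ester.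
- Comparison: the ring-forming event is a cationic rearrangement with several competing channels in place of a base-mediated 5-exo SN2 reaction; the structures reached are equal (A8 is 15); the step economy is better in the alternative.

Key step: step 6

Assumption: 14 is bought as the single (R) enantiomer; if only the (S) acid or the racemate were at hand, an auxiliary-based α-methylation of butanoic acid would have to supply it.

## Route

Step 1
Reactants: 1 4-acetylphenyl acetate
Product: 2 4-[(1R)-1-hydroxyethyl]phenyl acetate
Conditions: RuCl(p-cymene)[(R,R)-TsDPEN] (1 mol%), HCO2H/Et3N (5:2), 30 °C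
Reagents that add atoms: none
Why: Noyori asymmetric transfer hydrogenation of an aryl methyl ketone; hydride and proton pass from Ru–H and N–H through a six-membered transition state in which the aryl group lies under the η6-arene, so the (R,R) ligand should give the (R) carbinol. The aryl acetate is inert in the formic acid medium and makes the product less prone to ionise than a free para-hydroxy compound.

Step 2
Reactants: 2 4-[(1R)-1-hydroxyethyl]phenyl acetate
Product: 3 4-[(1R)-1-{[tert-butyl(dimethyl)silyl]oxy}ethyl]phenyl acetate
Conditions: TBSOTf, 2,6-lutidine, CH2Cl2, −78 to 0 °C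
Reagents that add atoms: tert-butyldimethylsilyl trifluoromethanesulfonate, CC(C)(C)[Si](C)(C)OS(=O)(=O)C(F)(F)F
Why: O-silylation of a secondary alcohol with a silyl triflate and a hindered pyridine base; no bond to the stereocentre is touched, and the absence of imidazole or DMAP avoids acyl transfer from the aryl acetate.

Step 3
Reactants: 3 4-[(1R)-1-{[tert-butyl(dimethyl)silyl]oxy}ethyl]phenyl acetate
Product: 4 4-[(1R)-1-{[tert-butyl(dimethyl)silyl]oxy}ethyl]phenol
Conditions: pyrrolidine, CH2Cl2, 0 °C to rt
Reagents that add atoms: none
Why: Aminolysis of an aryl acetate; a phenoxide is a far better leaving group than an alkoxide, so a secondary amine removes the acetyl group under nearly neutral conditions and leaves the silyl ether. The siloxy group is a poor nucleofuge, so the liberated phenol should not fragment to a quinone methide.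

Step 4
Reactants: 5 3-methylbut-2-en-1-ol
Product: 6 [(2R)-3,3-dimethyloxiran-2-yl]methanol
Conditions: Ti(OiPr)4 (5 mol%), D-(−)-diethyl tartrate (7 mol%), t-BuOOH, 4 Å molecular sieves, CH2Cl2, −20 °C; non-aqueous work-up, distillation
Reagents that add atoms: tert-butyl hydroperoxide, CC(C)(C)OO
Why: Katsuki–Sharpless asymmetric epoxidation of a primary allylic alcohol; alkoxide and peroxide are held on the titanium tartrate, which delivers oxygen to one face of the alkene. The D-(−)-tartrate ester should give the (2R) epoxy alcohol, the mirror image of the (2S) series obtained with the L-(+) ester.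

Step 5
Reactants: 6 [(2R)-3,3-dimethyloxiran-2-yl]methanol
Product: 7 (2S)-3,3-dimethyloxirane-2-carbaldehyde
Conditions: Dess–Martin periodinane, NaHCO3, CH2Cl2, 0 °C to rt; filtration, careful concentration, used at once
Reagents that add atoms: none
Why: Dess–Martin oxidation of a primary alcohol stops at the aldehyde under buffered, anhydrous conditions that spare the epoxide and allow a non-aqueous isolation of the small, water-soluble product. The stereocentre is untouched; its descriptor changes from R to S only because the formyl group outranks the CMe2 carbon.

Step 6
Reactants: 4 4-[(1R)-1-{[tert-butyl(dimethyl)silyl]oxy}ethyl]phenol, 7 (2S)-3,3-dimethyloxirane-2-carbaldehyde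
Product: 10 (2S,3S)-5-[(1R)-1-{[tert-butyl(dimethyl)silyl]oxy}ethyl]-2-(2-hydroxypropan-2-yl)-2,3-dihydro-1-benzofuran-3-ol, via bromomagnesium phenoxide 8 (not isolated), via syn epoxy alcohol 9 (not isolated)
Conditions: EtMgBr (1.0 equiv), Et2O, 0 °C; solvent exchanged for CH2Cl2; 7, −20 °C to rt; then MeOH, Cs2CO3, rt
Reagents that add atoms: none
Why: Proposed new method: the bromomagnesium phenoxide 8 should bind the aldehyde oxygen of 7 and deliver its ortho carbon to the carbonyl carbon through a six-membered cyclic transition state, the closest known reaction type being the ortho-specific hydroxyalkylation of magnesium phenoxides with α-alkoxy aldehydes in non-coordinating solvents, which has not been shown for α,β-epoxy aldehydes or in tandem with an epoxide opening. Because the para position carries the side chain and the two ortho positions are equivalent, C-alkylation can only give the C3a–C3 bond. The new C3 centre is controlled by the stereocentre of 7 through chelation: divalent magnesium bridging the carbonyl and epoxide oxygens holds the C=O and C–O bonds syn-periplanar, the aryl carbon attacks the face away from the CMe2 group, and the syn adduct 9 with (S) configuration at the carbinol carbon results, by the same chelate model that accounts for anti-selective hydride reduction of α,β-epoxy ketones. Methanol and Cs2CO3 then free the phenoxide while the benzylic hydroxyl stays protonated, so that Payne migration of the epoxide is not expected. The phenoxide oxygen opens the epoxide at the neighbouring secondary carbon in a 5-exo-tet closure (SN2, inversion) and not at the tertiary carbon (6-endo-tet), which forms O1–C2 and closes ring B. C2 is thereby fixed by inversion of the epoxide centre, and syn addition followed by inversion places the 2-hydroxypropan-2-yl group and the C3 hydroxyl trans. The step needs ortho regioselectivity (secured by the occupied para position and the magnesium template), syn facial selectivity (secured only by the chelate, hence magnesium and CH2Cl2) and exo ring opening (secured by the basic medium and the substitution pattern of the epoxide); the silyl ether cannot leave when the phenoxide is formed, as an ester on that oxygen would.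

Step 7
Reactants: 10 (2S,3S)-5-[(1R)-1-{[tert-butyl(dimethyl)silyl]oxy}ethyl]-2-(2-hydroxypropan-2-yl)-2,3-dihydro-1-benzofuran-3-ol
Product: 11 (2S,3S)-5-[(1R)-1-{[tert-butyl(dimethyl)silyl]oxy}ethyl]-2-(2-hydroxypropan-2-yl)-2,3-dihydro-1-benzofuran-3-yl 3-methylbutanoate
Conditions: 3-methylbutanoic anhydride (1.2 equiv), Et3N, DMAP (cat.), CH2Cl2, 0 °C
Reagents that add atoms: 3-methylbutanoic anhydride, CC(C)CC(=O)OC(=O)CC(C)C
Why: DMAP-catalysed acylation; the secondary C3 hydroxyl reacts, the tertiary hydroxyl should not at 0 °C with a slight excess of anhydride, and no stereocentre is involved.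

Step 8
Reactants: 11 (2S,3S)-5-[(1R)-1-{[tert-butyl(dimethyl)silyl]oxy}ethyl]-2-(2-hydroxypropan-2-yl)-2,3-dihydro-1-benzofuran-3-yl 3-methylbutanoate
Product: 12 (2R,3S)-5-[(1R)-1-{[tert-butyl(dimethyl)silyl]oxy}ethyl]-2-(prop-1-en-2-yl)-2,3-dihydro-1-benzofuran-3-yl 3-methylbutanoate
Conditions: SOCl2, pyridine, CH2Cl2, −20 to 0 °C
Reagents that add atoms: none
Why: Dehydration of a tertiary alcohol through its chlorosulfite with pyridine as base (E2); the six methyl hydrogens are more accessible than the single C2–H flanked by O1 and the C3 ester, so the 1,1-disubstituted alkene should predominate over the enol ether. The descriptor at C2 changes from S to R without any change in geometry.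

Step 9
Reactants: 12 (2R,3S)-5-[(1R)-1-{[tert-butyl(dimethyl)silyl]oxy}ethyl]-2-(prop-1-en-2-yl)-2,3-dihydro-1-benzofuran-3-yl 3-methylbutanoate
Product: 13 (2R,3S)-5-[(1R)-1-hydroxyethyl]-2-(prop-1-en-2-yl)-2,3-dihydro-1-benzofuran-3-yl 3-methylbutanoate
Conditions: HF·pyridine, pyridine, THF, 0 °C to rt
Reagents that add atoms: none
Why: Fluoride cleavage of the silyl ether in a pyridine-buffered medium that is neither basic enough to move or cleave the C3 ester nor acidic enough to ionise the benzylic carbinol; the Si–O bond is broken and not the C–O bond, so the (R) centre is retained.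

Step 10
Reactants: 13 (2R,3S)-5-[(1R)-1-hydroxyethyl]-2-(prop-1-en-2-yl)-2,3-dihydro-1-benzofuran-3-yl 3-methylbutanoate, 14 (2R)-2-methylbutanoic acid
Product: 15 (1R)-1-[(2R,3S)-3-[(3-methylbutanoyl)oxy]-2-(prop-1-en-2-yl)-2,3-dihydro-1-benzofuran-5-yl]ethyl (2R)-2-methylbutanoate
Conditions: DIC, DMAP (cat.), CH2Cl2, 0 °C to rt
Reagents that add atoms: none
Why: Steglich esterification; the acid is activated by the carbodiimide and DMAP under neutral conditions and the alcohol attacks through oxygen, so its configuration is retained. An α-alkyl acid activated in this way is not expected to epimerise at 0 °C.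

Step 11
Reactants: 15 (1R)-1-[(2R,3S)-3-[(3-methylbutanoyl)oxy]-2-(prop-1-en-2-yl)-2,3-dihydro-1-benzofuran-5-yl]ethyl (2R)-2-methylbutanoate
Product: 17 (1R)-1-[(2R,3S)-3-[(3-methylbutanoyl)oxy]-2-(3-oxoprop-1-en-2-yl)-2,3-dihydro-1-benzofuran-5-yl]ethyl (2R)-2-methylbutanoate, via allylic alcohol 16 (not isolated)
Conditions: SeO2 (0.3 equiv), t-BuOOH, CH2Cl2, rt; crude product then MnO2, CH2Cl2, rt
Reagents that add atoms: selenium dioxide, O=[Se]=O; tert-butyl hydroperoxide, CC(C)(C)OO
Why: Allylic oxidation with SeO2 (ene reaction at the terminal alkene carbon, then [2,3]-sigmatropic shift) restores the 1,1-disubstituted alkene and oxygenates the methyl group, which should react in preference to the hindered, oxygen-bearing C2–H. MnO2 then takes the primary allylic alcohol 16 to the enal under neutral conditions; no stereocentre is touched.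

## Compound list

1 | 4-acetylphenyl acetate | CC(=O)Oc1ccc(C(C)=O)cc1 | starting material
2 | 4-[(1R)-1-hydroxyethyl]phenyl acetate | CC(=O)Oc1ccc([C@@H](C)O)cc1 | intermediate
3 | 4-[(1R)-1-{[tert-butyl(dimethyl)silyl]oxy}ethyl]phenyl acetate | CC(=O)Oc1ccc([C@@H](C)O[Si](C)(C)C(C)(C)C)cc1 | intermediate
4 | 4-[(1R)-1-{[tert-butyl(dimethyl)silyl]oxy}ethyl]phenol | Oc1ccc([C@@H](C)O[Si](C)(C)C(C)(C)C)cc1 | intermediate
5 | 3-methylbut-2-en-1-ol | CC(C)=CCO | starting material
6 | [(2R)-3,3-dimethyloxiran-2-yl]methanol | OC[C@H]1OC1(C)C | intermediate
7 | (2S)-3,3-dimethyloxirane-2-carbaldehyde | O=C[C@H]1OC1(C)C | intermediate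
8 | bromo{4-[(1R)-1-{[tert-butyl(dimethyl)silyl]oxy}ethyl]phenoxy}magnesium | Br[Mg]Oc1ccc([C@@H](C)O[Si](C)(C)C(C)(C)C)cc1 | intermediate
9 | 4-[(1R)-1-{[tert-butyl(dimethyl)silyl]oxy}ethyl]-2-{(S)-[(2R)-3,3-dimethyloxiran-2-yl](hydroxy)methyl}phenol (present as its magnesium salt) | Oc1ccc([C@@H](C)O[Si](C)(C)C(C)(C)C)cc1[C@H](O)[C@H]1OC1(C)C | intermediate
10 | (2S,3S)-5-[(1R)-1-{[tert-butyl(dimethyl)silyl]oxy}ethyl]-2-(2-hydroxypropan-2-yl)-2,3-dihydro-1-benzofuran-3-ol | CC(C)(O)[C@H]1Oc2ccc([C@@H](C)O[Si](C)(C)C(C)(C)C)cc2[C@@H]1O | intermediate
11 | (2S,3S)-5-[(1R)-1-{[tert-butyl(dimethyl)silyl]oxy}ethyl]-2-(2-hydroxypropan-2-yl)-2,3-dihydro-1-benzofuran-3-yl 3-methylbutanoate | CC(C)(O)[C@H]1Oc2ccc([C@@H](C)O[Si](C)(C)C(C)(C)C)cc2[C@@H]1OC(=O)CC(C)C | intermediate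
12 | (2R,3S)-5-[(1R)-1-{[tert-butyl(dimethyl)silyl]oxy}ethyl]-2-(prop-1-en-2-yl)-2,3-dihydro-1-benzofuran-3-yl 3-methylbutanoate | C=C(C)[C@H]1Oc2ccc([C@@H](C)O[Si](C)(C)C(C)(C)C)cc2[C@@H]1OC(=O)CC(C)C | intermediate
13 | (2R,3S)-5-[(1R)-1-hydroxyethyl]-2-(prop-1-en-2-yl)-2,3-dihydro-1-benzofuran-3-yl 3-methylbutanoate | C=C(C)[C@H]1Oc2ccc([C@@H](C)O)cc2[C@@H]1OC(=O)CC(C)C | intermediate
14 | (2R)-2-methylbutanoic acid | CC[C@@H](C)C(=O)O | starting material
15 | (1R)-1-[(2R,3S)-3-[(3-methylbutanoyl)oxy]-2-(prop-1-en-2-yl)-2,3-dihydro-1-benzofuran-5-yl]ethyl (2R)-2-methylbutanoate | C=C(C)[C@H]1Oc2ccc([C@@H](C)OC(=O)[C@H](C)CC)cc2[C@@H]1OC(=O)CC(C)C | intermediate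
16 | (1R)-1-[(2R,3S)-2-(3-hydroxyprop-1-en-2-yl)-3-[(3-methylbutanoyl)oxy]-2,3-dihydro-1-benzofuran-5-yl]ethyl (2R)-2-methylbutanoate | C=C(CO)[C@H]1Oc2ccc([C@@H](C)OC(=O)[C@H](C)CC)cc2[C@@H]1OC(=O)CC(C)C | intermediate
17 | (1R)-1-[(2R,3S)-3-[(3-methylbutanoyl)oxy]-2-(3-oxoprop-1-en-2-yl)-2,3-dihydro-1-benzofuran-5-yl]ethyl (2R)-2-methylbutanoate | C=C(C=O)[C@H]1Oc2ccc([C@@H](C)OC(=O)[C@H](C)CC)cc2[C@@H]1OC(=O)CC(C)C | target

## Step count and least certain steps

Total: 11 steps (three to 4, two to 7, the key step, five from 10 to 17). Longest linear sequence: 9 steps (steps 1–3 and 6–11, from 1 to 17).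

Step 6 (key step, new method).
- What may go wrong: facial selectivity may be lost if the epoxide oxygen does not chelate, and a Felkin–Anh-type addition would lead to the cis series. The Lewis-acidic magnesium bromide species may open or rearrange the epoxide before the C–C bond forms, and a second phenol may condense with the benzylic carbinol.
- Tuning within the step: a halide-free magnesium bis(phenoxide) from n-Bu2Mg and a lower temperature are the first adjustments.
- Fallback (known chemistry, different approach): it sets out from 4 (with 7) and rejoins the route at 11.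
  - 4 is brominated ortho to the hydroxyl (NBS, i-Pr2NH cat., CH2Cl2, 0 °C) to give 2-bromo-4-[(1R)-1-{[tert-butyl(dimethyl)silyl]oxy}ethyl]phenol F1.
  - Deprotonation and bromine–lithium exchange (n-BuLi, 2.1 equiv, THF, −78 °C) give the ortho-lithiated lithium phenoxide, which is added to 7. Without a chelating metal the Felkin–Anh adduct 4-[(1R)-1-{[tert-butyl(dimethyl)silyl]oxy}ethyl]-2-{(R)-[(2R)-3,3-dimethyloxiran-2-yl](hydroxy)methyl}phenol F2 should predominate over 9.
  - Cs2CO3 in MeOH closes both adducts by the same 5-exo opening: 9 gives 10, which continues by step 7, and F2 gives the cis diol (2S,3R)-5-[(1R)-1-{[tert-butyl(dimethyl)silyl]oxy}ethyl]-2-(2-hydroxypropan-2-yl)-2,3-dihydro-1-benzofuran-3-ol F3.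
  - F3 is esterified under Mitsunobu conditions (3-methylbutanoic acid, PPh3, DIAD, THF, 0 °C), which acylates the secondary benzylic C3 oxygen with inversion and leaves the tertiary hydroxyl, to give 11. Both diastereomers therefore converge on 11.

Step 11.
- What may go wrong: oxidation may compete at the allylic C2–H, the 1,1-disubstituted alkene may react slowly, selenous acid may promote loss of the C3 ester with aromatisation, and the enal may isomerise or add nucleophiles during isolation.
- Fallback: it sets out from 15 and returns at 17. A Schenck ene reaction (O2, tetraphenylporphyrin, visible light, CH2Cl2, 0 °C) adds singlet oxygen to the terminal alkene carbon with removal of a methyl hydrogen and gives the allylic hydroperoxide (1R)-1-[(2R,3S)-2-(3-hydroperoxyprop-1-en-2-yl)-3-[(3-methylbutanoyl)oxy]-2,3-dihydro-1-benzofuran-5-yl]ethyl (2R)-2-methylbutanoate F4. Dehydration with Ac2O and pyridine (Kornblum–DeLaMare type) gives 17.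

Step 8.
- What may go wrong: elimination may go toward C2 (enol ether, then aromatisation by loss of the acid), the C3 ester carbonyl may participate at the tertiary centre and cause acyl migration, or the tertiary chloride may form instead.
- Fallback: it sets out from 10 and returns at 12, and removes the participating ester from the dehydration.
  - The C3 hydroxyl is silylated (TESCl, imidazole, CH2Cl2, 0 °C) to 2-[(2S,3S)-5-[(1R)-1-{[tert-butyl(dimethyl)silyl]oxy}ethyl]-3-[(triethylsilyl)oxy]-2,3-dihydro-1-benzofuran-2-yl]propan-2-ol F5.
  - The tertiary alcohol is dehydrated by syn elimination with the Burgess reagent (toluene, 50 °C) to tert-butyl(dimethyl){(1R)-1-[(2R,3S)-2-(prop-1-en-2-yl)-3-[(triethylsilyl)oxy]-2,3-dihydro-1-benzofuran-5-yl]ethoxy}silane F6.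
  - The more labile triethylsilyl ether is removed selectively (HF·pyridine, pyridine, THF, 0 °C, short reaction time) to (2R,3S)-5-[(1R)-1-{[tert-butyl(dimethyl)silyl]oxy}ethyl]-2-(prop-1-en-2-yl)-2,3-dihydro-1-benzofuran-3-ol F7.
  - F7 is acylated as in step 7 to give 12.

Step 4.
- What may go wrong: the small, water-miscible and volatile epoxy alcohol may be lost during isolation, and the enantiomeric purity may be too low; the deficit would be carried into 10 as a diastereomer that is hard to separate.
- Fallback: it sets out from 5 and returns at 6. The epoxidation is run as in step 4 and the product is acylated in the same flask (4-nitrobenzoyl chloride, Et3N, 0 °C) to [(2R)-3,3-dimethyloxiran-2-yl]methyl 4-nitrobenzoate F8, a crystalline solid that can be extracted and recrystallised to raise the enantiomeric purity. Methanolysis (K2CO3 cat., MeOH, 0 °C) and distillation return 6.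

## Further compounds

F1 | step 6 | 2-bromo-4-[(1R)-1-{[tert-butyl(dimethyl)silyl]oxy}ethyl]phenol | Oc1ccc([C@@H](C)O[Si](C)(C)C(C)(C)C)cc1Br
F2 | step 6 | 4-[(1R)-1-{[tert-butyl(dimethyl)silyl]oxy}ethyl]-2-{(R)-[(2R)-3,3-dimethyloxiran-2-yl](hydroxy)methyl}phenol | Oc1ccc([C@@H](C)O[Si](C)(C)C(C)(C)C)cc1[C@@H](O)[C@H]1OC1(C)C
F3 | step 6 | (2S,3R)-5-[(1R)-1-{[tert-butyl(dimethyl)silyl]oxy}ethyl]-2-(2-hydroxypropan-2-yl)-2,3-dihydro-1-benzofuran-3-ol | CC(C)(O)[C@H]1Oc2ccc([C@@H](C)O[Si](C)(C)C(C)(C)C)cc2[C@H]1O
F4 | step 11 | (1R)-1-[(2R,3S)-2-(3-hydroperoxyprop-1-en-2-yl)-3-[(3-methylbutanoyl)oxy]-2,3-dihydro-1-benzofuran-5-yl]ethyl (2R)-2-methylbutanoate | C=C(COO)[C@H]1Oc2ccc([C@@H](C)OC(=O)[C@H](C)CC)cc2[C@@H]1OC(=O)CC(C)C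
F5 | step 8 | 2-[(2S,3S)-5-[(1R)-1-{[tert-butyl(dimethyl)silyl]oxy}ethyl]-3-[(triethylsilyl)oxy]-2,3-dihydro-1-benzofuran-2-yl]propan-2-ol | CC(C)(O)[C@H]1Oc2ccc([C@@H](C)O[Si](C)(C)C(C)(C)C)cc2[C@@H]1O[Si](CC)(CC)CC
F6 | step 8 | tert-butyl(dimethyl){(1R)-1-[(2R,3S)-2-(prop-1-en-2-yl)-3-[(triethylsilyl)oxy]-2,3-dihydro-1-benzofuran-5-yl]ethoxy}silane | C=C(C)[C@H]1Oc2ccc([C@@H](C)O[Si](C)(C)C(C)(C)C)cc2[C@@H]1O[Si](CC)(CC)CC
F7 | step 8 | (2R,3S)-5-[(1R)-1-{[tert-butyl(dimethyl)silyl]oxy}ethyl]-2-(prop-1-en-2-yl)-2,3-dihydro-1-benzofuran-3-ol | C=C(C)[C@H]1Oc2ccc([C@@H](C)O[Si](C)(C)C(C)(C)C)cc2[C@@H]1O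
F8 | step 4 | [(2R)-3,3-dimethyloxiran-2-yl]methyl 4-nitrobenzoate | O=C(OC[C@H]1OC1(C)C)c1ccc([N+](=O)[O-])cc1
A1 | alternative 1 | (1R)-1-(3-formyl-4-hydroxyphenyl)ethyl (2R)-2-methylbutanoate | O=Cc1cc([C@@H](C)OC(=O)[C@H](C)CC)ccc1O
A2 | alternative 1 | (2R,5R)-2,5-dimethyl-1-(2-methylprop-2-en-1-yl)thiolan-1-ium bromide | C=C(C)C[S+]1[C@H](C)CC[C@H]1C.[Br-]
A3 | alternative 1 | (1R)-1-[(2R,3S)-3-hydroxy-2-(prop-1-en-2-yl)-2,3-dihydro-1-benzofuran-5-yl]ethyl (2R)-2-methylbutanoate | C=C(C)[C@H]1Oc2ccc([C@@H](C)OC(=O)[C@H](C)CC)cc2[C@@H]1O
A4 | alternative 2 | (1R)-1-{3-[(1R)-1-{[tert-butyl(dimethyl)silyl]oxy}buta-2,3-dien-1-yl]-4-hydroxyphenyl}ethyl (2R)-2-methylbutanoate | Oc1ccc([C@@H](C)OC(=O)[C@H](C)CC)cc1[C@@H](C=C=C)O[Si](C)(C)C(C)(C)C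
A5 | alternative 2 | (1R)-1-[(2R,3S)-3-{[tert-butyl(dimethyl)silyl]oxy}-2-{3-[methoxy(methyl)amino]-3-oxoprop-1-en-2-yl}-2,3-dihydro-1-benzofuran-5-yl]ethyl (2R)-2-methylbutanoate | C=C(C(=O)N(C)OC)[C@H]1Oc2ccc([C@@H](C)OC(=O)[C@H](C)CC)cc2[C@@H]1O[Si](C)(C)C(C)(C)C
A6 | alternative 3 | (1R)-1-(2,2-dimethyl-2H-chromen-6-yl)ethyl (2R)-2-methylbutanoate | CC1(C)C=Cc2cc([C@@H](C)OC(=O)[C@H](C)CC)ccc2O1
A7 | alternative 3 | (1R)-1-[(3R,4S)-3-hydroxy-2,2-dimethyl-4-[(3-methylbutanoyl)oxy]-3,4-dihydro-2H-chromen-6-yl]ethyl (2R)-2-methylbutanoate | CC1(C)Oc2ccc([C@@H](C)OC(=O)[C@H](C)CC)cc2[C@H](OC(=O)CC(C)C)[C@H]1O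
A8 | alternative 3 | (1R)-1-[(2R,3S)-3-[(3-methylbutanoyl)oxy]-2-(prop-1-en-2-yl)-2,3-dihydro-1-benzofuran-5-yl]ethyl (2R)-2-methylbutanoate | C=C(C)[C@H]1Oc2ccc([C@@H](C)OC(=O)[C@H](C)CC)cc2[C@@H]1OC(=O)CC(C)C
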